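Readings and results come from a simulation with made-up constants; scatter was added.

**Minutes on this flask**

Slowness came first: the analyst reported that the electrophile takes 90.0 min to fall to 7.9% in Wednesday's run and to 8.0% in Sunday's, although Sunday's held more free base, and she proposed 92.1% reacted for this flask at the same time, assuming that the held gas keeps refilling the nucleophile.

the same everywhere: gas 9.2 mM (held)

| flask | electrophile | free base | remark | time |
|---|---|---|---|---|
| Wednesday's | 42 mM | 47 mM | run made earlier |  |
| Sunday's | 42 mM | 74 mM | run made earlier |  |
| Thursday's | 21 mM | 33.6 mM | run made earlier |  |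
| flask | 42 mM | 33.6 mM |  | 1.5 h |

- Wednesday's (time / min: electrophile / %, target / %): 6.00: 85.8, 13.7; 20.0: 58.8, 39.9; 30.0: 44.6, 53.6; 50.0: 25.4, 69.8; 60.0: 19.1, 74.9; 90.0: 7.9, 80.6
- Sunday's (time / min: electrophile / %, target / %): 8.00: 81.5, 18.7; 12.0: 72.9, 27.1; 20.0: 58.7, 40.7; 30.0: 44.5, 54.1; 50.0: 25.6, 70.1; 90.0: 8.0, 80.6
- Thursday's (time / min: electrophile / %, target / %): 8.00: 80.7, 18.8; 15.0: 66.5, 32.7; 25.0: 50.3, 48.0; 50.0: 25.7, 70.7; 90.0: 8.5, 81.0

(standard deviation of a reading: 0.3 percentage points)

- at the start none of the gas is in solution
- the earlier runs do not show how much of nucleophile is bound; that part of a forecast is a guess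

* part of the electrophile that has reacted at 1.5 h
* share of the unused nucleophile that is free and not bound as protonated nucleophile, at 1.5 h

The process chemist objected that the earlier runs held more free base than electrophile, whereas this flask's charge covers 80.0% of the electrophile, which makes free base the limiting reagent for taking up acid. Assuming one acid per electrophile reacted and that free base takes it first, he wrote that balance and named the uncovered acid, the fraction of the charge reacted beyond the cover, 12.1%. The meeting accepted, as a guess, that this acid sits on nucleophile, and with free nucleophile at its ceiling of 21.9% of the charge, the analyst put the free share at 64.4%.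

The forecast gives 91.7% reacted and a free share of 56%, lower than this reckoning, and says of that share, “This part is a guess”.

The flask gives 91.6% reacted and 63.0% free.

    electrophile + nucleophile → acid set free + target (k = 0.0510 L mol⁻¹ s⁻¹)
    nucleophile + acid set free ⇌ protonated nucleophile, settled at all times (K = 2000 L mol⁻¹)
    acid set free + free base ⇌ salt of the base, settled at all times (K = 1.40 × 10⁵ L mol⁻¹)
    gas ⇌ nucleophile, rate k4*(csat - [nucleophile]) (kL = 0.0465 s⁻¹)
    nucleophile + target → over-reaction product (k = 0.00372 L mol⁻¹ s⁻¹)
    electrophile → decomposition product (k = 1.10 × 10⁻⁷ s⁻¹)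

In this flask a gap in nucleophile closes with a half-life of 14.9 s, far shorter than the half-life of 0.16 h that reaction with electrophile gives nucleophile at 0.378 h, and at 1.50 h free nucleophile stands at 21.7% of the charge, while 2.4% of the free base remains, which makes the uncovered acid 13.5% of the charge, and protonated nucleophile and acid set free together hold 13.4%. The neighbour with 20 mM of free base has a cover of 47.6%, and its 91.4% reacted leaves uncovered acid of 43.8%, which puts its free share at 33.3%, and it stands at 34.1%.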